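**Retrosynthetic overview**
1. Feature: the single carbocycle is numbered C1 = C(Cl)CH2Br, C2 = CHCl, C3, C4 = CHCl, C5 = C(CH3)(chlorovinyl), C6. Atoms C6–C1–C2 plus the exocyclic carbon on C1 form a 2-methyleneallyl unit. It bridges C5 and C3, the two α-carbons of a carbonyl group placed at C4.
2. Key disconnection: C3–C2 and C5–C6, so racemic keto diester 3 + biscarbonate 5 give cyclohexanone 7. The only carbocycle closes here, and quaternary C5 is set by a chiral palladium catalyst.
3. C4: ketone → enol triflate → chloroalkene → HAT hydrogenation. This is run inside a temporary C1–O–CH2–C5 bridge (a sacrificial second ring) that fixes the face of hydrogen delivery. The enol triflate is made before the C1 carbonyl exists, so two ketones never compete.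
4. C5 side chain: CH2OH → CHO → (E)-CH=CHCl (Takai). C2: axial bromide, then chloride with inversion.
5. C1: ketone → methylene → epoxide from the equatorial face → tertiary chloride with inversion → CH2OH → CH2Br (Appel).

Key step: step 3

Remark: locants C1–C6 in the Why lines are those of the target ring given in line 1, not those of the systematic names.
Assumption: the (R,R) ligand is written for the (S) ester 7. The sense of induction for a tethered acyclic enolate cannot be read safely from intermolecular cases, so the equally available (S,S) antipode is used if the sense proves opposite.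

**Step 1**
Reactants: 1 methyl 2-methyl-3-oxobutanoate; 2 di-tert-butyl dicarbonate
Product: 3 5-tert-butyl 1-methyl 2-methyl-3-oxopentanedioate (racemic)
Conditions: 1 (2.1 equiv), NaH, THF, 0 °C; n-BuLi, 0 °C; 2 (1.0 equiv), −78 to 0 °C; cold 1 M HCl
Reagents that add atoms: none
Why: γ-Acylation of a β-keto ester dianion, in which the terminal carbanion is by far the more nucleophilic site and attacks the dicarbonate to give the tert-butyl ester, while the second equivalent of dianion serves as base for the more acidic 3-oxoglutarate product so that proton transfer does not stop the acylation halfway (regenerated 1 is distilled off).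

**Step 2**
Reactants: 4 2-methylidenepropane-1,3-diol
Product: 5 2-methylidenepropane-1,3-diyl dimethyl biscarbonate
Conditions: ClCO2Me (2.4 equiv), pyridine, CH2Cl2, 0 °C to rt
Reagents that add atoms: methyl chloroformate, COC(=O)Cl
Why: Simple O-acylation of both primary allylic alcohols with a chloroformate, which gives a bis-electrophile whose leaving groups release their own base (methoxide) on ionisation.

**Step 3**
Reactants: 3 5-tert-butyl 1-methyl 2-methyl-3-oxopentanedioate; 5 2-methylidenepropane-1,3-diyl dimethyl biscarbonate
Product: 7 1-tert-butyl 3-methyl (3S)-3-methyl-5-methylidene-2-oxocyclohexane-1,3-dicarboxylate (epimers at the tert-butyl ester carbon), via monoallylated keto diester 6 (not isolated)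
Conditions: Pd2(dba)3·CHCl3 (2.5 mol %), (R,R)-N,N′-(cyclohexane-1,2-diyl)bis[2-(diphenylphosphino)benzamide] (7.5 mol %), degassed toluene, 0.05 M, 0 °C to rt, 5 added over 4 h to 3 (1.1 equiv)
Reagents that add atoms: none
Why: Proposed new method: zerovalent palladium ionises one carbonate of 5 to a 2-substituted π-allyl complex, the expelled methoxide deprotonates 3 at its more acidic and unhindered C3 methylene, and C-allylation (C3–C2) gives 6, whose remaining carbonate is ionised in turn. The closest known reactions are the racemic palladium-catalysed α,α′-annulation of 3-oxoglutarates with 2-methylenepropane-1,3-diyl diesters and the asymmetric Tsuji–Trost alkylation of β-keto esters to quaternary carbons with this ligand class, and what is new is their merger on an acyclic, racemic, unsymmetrical keto diester. The ring closes by attack of the C5 enolate carbon on a CH2 terminus of the tethered π-allyl unit (tether on the central carbon C1), a six-membered closure that forms C5–C6 and leaves C1=CH2 exocyclic, whereas attack by C3 would give a cyclobutane and should not compete. C5 is the only lasting stereocentre: 3 and 6 racemise through a planar enolate, so both enantiomers converge, and the chiral pocket of the diphosphine selects the enolate face that meets the allyl terminus. The step needs alkylation at CH2 before CH(CH3), C- over O-alkylation and cyclisation over oligomerisation: acidity and hindrance fix the order, an O-allylated dihydropyran re-ionises under the catalyst and drains to the C-alkylated ketone, and slow addition of 5 at high dilution to a slight excess of 3 holds back oligomers and a further allylation at C3.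

**Step 4**
Reactants: 7 1-tert-butyl 3-methyl (3S)-3-methyl-5-methylidene-2-oxocyclohexane-1,3-dicarboxylate
Product: 9 methyl (1S)-1-methyl-5-methylidene-2-oxocyclohexane-1-carboxylate, via β-keto acid 8 (not isolated)
Conditions: SiO2 (chromatography grade), toluene, reflux
Reagents that add atoms: none
Why: Silica-promoted loss of isobutene from the tert-butyl ester followed by thermal decarboxylation of the β-keto acid, chosen because the nearly neutral medium should leave the acid-sensitive exocyclic methylene in place and, with no halide present, the methyl ester on quaternary C5 cannot undergo Krapcho-type cleavage, so C5 is untouched.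

**Step 5**
Reactants: 9 methyl (1S)-1-methyl-5-methylidene-2-oxocyclohexane-1-carboxylate
Product: 10 methyl (1S)-1-methyl-5-methylidene-2-(trifluoromethylsulfonyloxy)cyclohex-2-ene-1-carboxylate
Conditions: KN(SiMe3)2, THF, −78 °C; PhNTf2, −78 to 0 °C
Reagents that add atoms: N-phenylbis(trifluoromethanesulfonimide), O=S(=O)(N(c1ccccc1)S(=O)(=O)C(F)(F)F)C(F)(F)F
Why: Enol triflate formation from a potassium enolate, in which quaternary C5 allows the C4 ketone to enolise only towards C3 so that a single regioisomer is possible.

**Step 6**
Reactants: 10 methyl (1S)-1-methyl-5-methylidene-2-(trifluoromethylsulfonyloxy)cyclohex-2-ene-1-carboxylate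
Product: 11 methyl (1R)-2-chloro-1-methyl-5-methylidenecyclohex-2-ene-1-carboxylate
Conditions: Ni(cod)2 (10 mol %), LiCl (3 equiv), DMA/THF 1:3, rt
Reagents that add atoms: lithium chloride, [Li+].[Cl-]
Why: Nickel-catalysed halide exchange of an enol triflate (oxidative addition of zerovalent nickel into C–OTf, triflate/chloride metathesis, C–Cl reductive elimination), a known mild route to alkenyl chlorides that tolerates esters and isolated alkenes (the descriptor changes only because chlorine raises the CIP rank of C4).

**Step 7**
Reactants: 11 methyl (1R)-2-chloro-1-methyl-5-methylidenecyclohex-2-ene-1-carboxylate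
Product: 12 [(1R)-2-chloro-1-methyl-5-methylidenecyclohex-2-en-1-yl]methanol
Conditions: i-Bu2AlH (2.5 equiv), CH2Cl2, −78 to 0 °C; aq potassium sodium tartrate
Reagents that add atoms: none
Why: Standard aluminium hydride reduction of an ester to the primary alcohol, which leaves the alkenyl chloride and the 1,1-disubstituted alkene untouched and provides the hydroxyl group needed for the internal ketal.

**Step 8**
Reactants: 12 [(1R)-2-chloro-1-methyl-5-methylidenecyclohex-2-en-1-yl]methanol
Product: 14 (1R,5S)-2-chloro-5-methoxy-1-methyl-6-oxabicyclo[3.2.1]oct-2-ene, via hydroxy enone 13 (not isolated)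
Conditions: O3, CH2Cl2/MeOH 9:1, −78 °C, Sudan Red 7B end point; Me2S, to rt; concentrate; CSA (5 mol %), MeOH (5 equiv), CH2Cl2, 3 Å MS, rt
Reagents that add atoms: methanol, CO; ozone (oxygen in 13 only), [O-][O+]=O
Why: Chemoselective ozonolysis followed by acid-catalysed ketalisation, in which electrophilic ozone cleaves the electron-rich 1,1-disubstituted alkene much faster than the hindered electron-poor chloroalkene, and the γ-hydroxy ketone 13 is trapped as its five-membered cyclic methyl ketal whose tether can reach C1 only from the face carrying the CH2O group, so that the ketal centre is fixed by C5 and the β,γ-unsaturated ketone has no chance to slip into conjugation.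

**Step 9**
Reactants: 14 (1R,5S)-2-chloro-5-methoxy-1-methyl-6-oxabicyclo[3.2.1]oct-2-ene
Product: 15 (1R,2R,5S)-2-chloro-5-methoxy-1-methyl-6-oxabicyclo[3.2.1]octane
Conditions: Mn(dpm)3 (10 mol %), PhSiH3 (2 equiv), t-BuOOH (2 equiv), i-PrOH, rt, Ar
Reagents that add atoms: none
Why: Mukaiyama-type hydrogen-atom-transfer (HAT) hydrogenation, known to turn chloroalkenes into alkyl chlorides without loss of halogen, in which the manganese hydride formed from Mn(dpm)3 and PhSiH3 gives hydrogen to C3 and the α-chloro radical at C4 takes its second hydrogen on the axial lobe because the other lobe lies beside the axial C5–CH2–O bridge, so that chlorine ends equatorial and cis to the bridge carbon (4R in the target), which is also the more stable epimer.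

**Step 10**
Reactants: 15 (1R,2R,5S)-2-chloro-5-methoxy-1-methyl-6-oxabicyclo[3.2.1]octane
Product: 16 (3R,4R)-4-chloro-3-(hydroxymethyl)-3-methylcyclohexan-1-one
Conditions: 1 M HCl, THF, rt
Reagents that add atoms: water, O
Why: Acid hydrolysis of the mixed ketal, to which the secondary neopentyl chloride is inert, frees the C1 ketone and the primary alcohol (16 may rest partly as its bicyclic hemiketal, which does not matter for the next step).

**Step 11**
Reactants: 16 (3R,4R)-4-chloro-3-(hydroxymethyl)-3-methylcyclohexan-1-one
Product: 17 (1R,2R)-2-chloro-1-methyl-5-oxocyclohexane-1-carbaldehyde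
Conditions: Dess–Martin periodinane, CH2Cl2, 0 °C to rt
Reagents that add atoms: none
Why: Dess–Martin oxidation of the neopentyl primary alcohol under mild conditions drains the open hydroxy ketone from any hemiketal, and since the aldehyde has no α-hydrogen neither epimerisation at C5 nor β-elimination of the C4 chloride is possible.

**Step 12**
Reactants: 17 (1R,2R)-2-chloro-1-methyl-5-oxocyclohexane-1-carbaldehyde
Product: 18 (3R,4R)-4-chloro-3-[(E)-2-chloroethenyl]-3-methylcyclohexan-1-one
Conditions: CrCl2 (8 equiv), CHCl3 (3 equiv), THF, 65 °C
Reagents that add atoms: chloroform, ClC(Cl)Cl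
Why: Takai olefination with the gem-dichromium reagent ClCH(CrCl2)2, which is strongly E-selective, reacts with aldehydes far faster than with ketones and does not reduce unactivated alkyl chlorides.

**Step 13**
Reactants: 18 (3R,4R)-4-chloro-3-[(E)-2-chloroethenyl]-3-methylcyclohexan-1-one
Product: 20 (2R,4R,5R)-2-bromo-4-chloro-5-[(E)-2-chloroethenyl]-5-methylcyclohexan-1-one, via silyl enol ether 19 (not isolated)
Conditions: LiN(SiMe3)2, THF, −78 °C; Me3SiCl; then NBS, −78 to 0 °C
Reagents that add atoms: N-bromosuccinimide, O=C1CCC(=O)N1Br; chlorotrimethylsilane (atoms in 19 only), C[Si](C)(C)Cl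
Why: Kinetic deprotonation takes the unhindered C2–H and not the neopentyl C6–H (as in 3,3-disubstituted cyclohexanones), and bromination of the silyl enol ether follows the usual axial trajectory on the half-chair that keeps C4–Cl pseudo-equatorial (the other half-chair would bring bromine and C4–Cl syn-diaxial), which puts bromine axial on the face opposite to C4–Cl and the chlorovinyl group.

**Step 14**
Reactants: 20 (2R,4R,5R)-2-bromo-4-chloro-5-[(E)-2-chloroethenyl]-5-methylcyclohexan-1-one
Product: 21 (2S,4R,5R)-2,4-dichloro-5-[(E)-2-chloroethenyl]-5-methylcyclohexan-1-one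
Conditions: n-Bu4NCl (5 equiv), MeCN, 0 °C to rt
Reagents that add atoms: tetrabutylammonium chloride, CCCC[N+](CCCC)(CCCC)CCCC.[Cl-]
Why: Finkelstein-type halide exchange, in which the axial C–Br bond is aligned with the carbonyl π* orbital and is displaced by chloride in an SN2 reaction with inversion to give the equatorial chloride cis to C4–Cl, while the excess of chloride and the low temperature keep bromide-induced epimerisation of 20, chloride exchange on 21 and dehydrobromination slow.

**Step 15**
Reactants: 21 (2S,4R,5R)-2,4-dichloro-5-[(E)-2-chloroethenyl]-5-methylcyclohexan-1-one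
Product: 22 (1R,2R,4S)-2,4-dichloro-1-[(E)-2-chloroethenyl]-1-methyl-5-methylidenecyclohexane
Conditions: Cp2Ti(μ-CH2)(μ-Cl)AlMe2 (Tebbe reagent), pyridine (cat.), THF/toluene, −40 to 0 °C
Reagents that add atoms: Cp2Ti(μ-CH2)(μ-Cl)AlMe2, C[Al-]1(C)C[Ti](C2C=CC=C2)(C2C=CC=C2)[Cl+]1
Why: Tebbe methylenation, in which the titanium methylidene is oxophilic but practically non-basic, so that the carbonyl oxygen should be exchanged for CH2 through an oxatitanacyclobutane without enolisation, epimerisation at C2 or the Favorskii and Darzens-type side reactions that a phosphorus ylide would invite.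

**Step 16**
Reactants: 22 (1R,2R,4S)-2,4-dichloro-1-[(E)-2-chloroethenyl]-1-methyl-5-methylidenecyclohexane
Product: 23 (3R,4S,6R,7R)-4,6-dichloro-7-[(E)-2-chloroethenyl]-7-methyl-1-oxaspiro[2.5]octane
Conditions: m-CPBA, CH2Cl2, 0 °C to rt
Reagents that add atoms: 3-chloroperbenzoic acid, OOC(=O)c1cccc(Cl)c1
Why: Prilezhaev epoxidation, in which the 1,1-disubstituted alkene, though slowed by the allylic chlorine, remains far more nucleophilic than the chlorovinyl group, and in the only reasonable chair (C2–Cl and C4–Cl equatorial, since the flipped chair would set them syn-diaxial) the axial chlorovinyl group on C5 blocks the axial approach to C1, so that oxygen is delivered from the equatorial side, trans to the chlorovinyl group.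

**Step 17**
Reactants: 23 (3R,4S,6R,7R)-4,6-dichloro-7-[(E)-2-chloroethenyl]-7-methyl-1-oxaspiro[2.5]octane
Product: 24 [(1S,2S,4R,5R)-1,2,4-trichloro-5-[(E)-2-chloroethenyl]-5-methylcyclohexyl]methanol
Conditions: HCl (2 M in Et2O, 1.5 equiv), CH2Cl2, −40 to 0 °C
Reagents that add atoms: hydrogen chloride, Cl
Why: Acid-mediated opening of a 2,2-disubstituted epoxide at its tertiary carbon (the borderline SN2 mode known for protonated epoxides), in which chloride attacks C1 anti to the departing oxygen, the inversion placing chlorine axial and cis to C2–Cl and turning the former epoxide CH2 into the equatorial CH2OH group, while the equatorial C2–Cl bond is gauche to C1–O and cannot participate.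

**Step 18**
Reactants: 24 [(1S,2S,4R,5R)-1,2,4-trichloro-5-[(E)-2-chloroethenyl]-5-methylcyclohexyl]methanol
Product: 25 violacene, (1R,2S,4R,5R)-1-(bromomethyl)-1,2,4-trichloro-5-[(E)-2-chloroethenyl]-5-methylcyclohexane
Conditions: CBr4, PPh3, CH2Cl2, 0 °C to reflux
Reagents that add atoms: carbon tetrabromide, BrC(Br)(Br)Br
Why: Appel reaction, in which bromide displaces the alkoxyphosphonium group at the primary carbon without touching any stereocentre (the C1 descriptor changes only through CIP ranking), mild heating making up for the neopentyl-like hindrance.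

**Compound list**
1 | methyl 2-methyl-3-oxobutanoate | COC(=O)C(C)C(C)=O | starting material
2 | di-tert-butyl dicarbonate | CC(C)(C)OC(=O)OC(=O)OC(C)(C)C | starting material
3 | 5-tert-butyl 1-methyl 2-methyl-3-oxopentanedioate (racemic) | COC(=O)C(C)C(=O)CC(=O)OC(C)(C)C | intermediate
4 | 2-methylidenepropane-1,3-diol | C=C(CO)CO | starting material
5 | 2-methylidenepropane-1,3-diyl dimethyl biscarbonate | COC(=O)OCC(=C)COC(=O)OC | intermediate
6 | 5-tert-butyl 1-methyl 4-{2-[(methoxycarbonyloxy)methyl]prop-2-enyl}-2-methyl-3-oxopentanedioate (stereoisomer mixture, not isolated) | COC(=O)C(C)C(=O)C(CC(=C)COC(=O)OC)C(=O)OC(C)(C)C | intermediate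
7 | 1-tert-butyl 3-methyl (3S)-3-methyl-5-methylidene-2-oxocyclohexane-1,3-dicarboxylate (epimers at the tert-butyl ester carbon) | C[C@]1(C(=O)OC)CC(=C)CC(C(=O)OC(C)(C)C)C1=O | intermediate
8 | (3S)-3-(methoxycarbonyl)-3-methyl-5-methylidene-2-oxocyclohexane-1-carboxylic acid (not isolated) | C[C@]1(C(=O)OC)CC(=C)CC(C(=O)O)C1=O | intermediate
9 | methyl (1S)-1-methyl-5-methylidene-2-oxocyclohexane-1-carboxylate | C[C@]1(C(=O)OC)CC(=C)CCC1=O | intermediate
10 | methyl (1S)-1-methyl-5-methylidene-2-(trifluoromethylsulfonyloxy)cyclohex-2-ene-1-carboxylate | C[C@]1(C(=O)OC)CC(=C)CC=C1OS(=O)(=O)C(F)(F)F | intermediate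
11 | methyl (1R)-2-chloro-1-methyl-5-methylidenecyclohex-2-ene-1-carboxylate | C[C@]1(C(=O)OC)CC(=C)CC=C1Cl | intermediate
12 | [(1R)-2-chloro-1-methyl-5-methylidenecyclohex-2-en-1-yl]methanol | C[C@]1(CO)CC(=C)CC=C1Cl | intermediate
13 | (5R)-4-chloro-5-(hydroxymethyl)-5-methylcyclohex-3-en-1-one (not isolated) | C[C@]1(CO)CC(=O)CC=C1Cl | intermediate
14 | (1R,5S)-2-chloro-5-methoxy-1-methyl-6-oxabicyclo[3.2.1]oct-2-ene | C[C@]12CO[C@](OC)(C1)CC=C2Cl | intermediate
15 | (1R,2R,5S)-2-chloro-5-methoxy-1-methyl-6-oxabicyclo[3.2.1]octane | C[C@]12CO[C@](OC)(C1)CC[C@H]2Cl | intermediate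
16 | (3R,4R)-4-chloro-3-(hydroxymethyl)-3-methylcyclohexan-1-one | C[C@]1(CO)CC(=O)CC[C@H]1Cl | intermediate
17 | (1R,2R)-2-chloro-1-methyl-5-oxocyclohexane-1-carbaldehyde | C[C@]1(C=O)CC(=O)CC[C@H]1Cl | intermediate
18 | (3R,4R)-4-chloro-3-[(E)-2-chloroethenyl]-3-methylcyclohexan-1-one | C[C@]1(/C=C/Cl)CC(=O)CC[C@H]1Cl | intermediate
19 | {[(4R,5R)-4-chloro-5-[(E)-2-chloroethenyl]-5-methylcyclohex-1-en-1-yl]oxy}trimethylsilane (not isolated) | C[C@]1(/C=C/Cl)CC(O[Si](C)(C)C)=CC[C@H]1Cl | intermediate
20 | (2R,4R,5R)-2-bromo-4-chloro-5-[(E)-2-chloroethenyl]-5-methylcyclohexan-1-one | C[C@]1(/C=C/Cl)CC(=O)[C@H](Br)C[C@H]1Cl | intermediate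
21 | (2S,4R,5R)-2,4-dichloro-5-[(E)-2-chloroethenyl]-5-methylcyclohexan-1-one | C[C@]1(/C=C/Cl)CC(=O)[C@@H](Cl)C[C@H]1Cl | intermediate
22 | (1R,2R,4S)-2,4-dichloro-1-[(E)-2-chloroethenyl]-1-methyl-5-methylidenecyclohexane | C[C@]1(/C=C/Cl)CC(=C)[C@@H](Cl)C[C@H]1Cl | intermediate
23 | (3R,4S,6R,7R)-4,6-dichloro-7-[(E)-2-chloroethenyl]-7-methyl-1-oxaspiro[2.5]octane | C[C@]1(/C=C/Cl)C[C@@]2(CO2)[C@@H](Cl)C[C@H]1Cl | intermediate
24 | [(1S,2S,4R,5R)-1,2,4-trichloro-5-[(E)-2-chloroethenyl]-5-methylcyclohexyl]methanol | C[C@]1(/C=C/Cl)C[C@](Cl)(CO)[C@@H](Cl)C[C@H]1Cl | intermediate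
25 | violacene, (1R,2S,4R,5R)-1-(bromomethyl)-1,2,4-trichloro-5-[(E)-2-chloroethenyl]-5-methylcyclohexane | C[C@]1(/C=C/Cl)C[C@](Cl)(CBr)[C@@H](Cl)C[C@H]1Cl | target

**Total step count:** 18. **Longest linear sequence:** 17 (steps 1 and 3 to 18; step 2 is a one-step branch).

**Steps most likely to fail**

Step 3 (Proposed new method).
- What may go wrong: the acyclic enolate can react through either geometry, so enantioface discrimination in the ring closure may be weak. O-allylation may persist, and intermolecular allylation may outrun cyclisation.
- Fallback (known chemistry, resolution in place of asymmetric catalysis): it sets out from 3 and 5. They are joined in the established racemic α,α′-annulation with the achiral catalyst Pd(PPh3)4 in THF to give racemic 1-tert-butyl 3-methyl 3-methyl-5-methylidene-2-oxocyclohexane-1,3-dicarboxylate F1.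
- Silica in refluxing toluene converts F1 through the racemic β-keto acid F2 into racemic methyl 1-methyl-5-methylidene-2-oxocyclohexane-1-carboxylate F3.
- Preparative supercritical-fluid chromatography on a chiral stationary phase separates F3 into 9 and its enantiomer, methyl (1R)-1-methyl-5-methylidene-2-oxocyclohexane-1-carboxylate F4, which is set aside. The route is rejoined at 9.

Step 17.
- What may go wrong: the neighbouring C2 chlorine lowers the cationic character at C1, and the axial chlorovinyl group hinders the required trajectory. Chloride may therefore attack the primary epoxide carbon. The activated epoxide may also ionise, with loss of stereochemical fidelity or with a hydride shift to an aldehyde.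
- Fallback: it sets out from 22 and replaces steps 16 to 18 by one direct bromochlorination with n-Bu4NBrCl2 in CH2Cl2 at −20 °C.
- The bromonium ion on the exocyclic alkene is opened by chloride at the tertiary carbon. The transition state that puts the small chlorine axial and the larger CH2Br group equatorial should be preferred. The electron-poor chlorovinyl group should stay untouched.
- This comes back to the route at 25 and makes no new compound.

Step 14.
- What may go wrong: repeated halide exchange or enolisation may erode the C2 configuration, and chloride may act as a base on the trans-diaxial H–C3/C2–Br pair, with loss of HBr.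
- Fallback: it sets out from 18 and replaces steps 13 to 15 by allylic oxidation and substitution.
- 18 is methylenated with Cp2Ti(μ-CH2)(μ-Cl)AlMe2 to (1R,2R)-2-chloro-1-[(E)-2-chloroethenyl]-1-methyl-5-methylidenecyclohexane F5.
- SeO2 (cat.) and t-BuOOH in CH2Cl2 oxidise the less hindered allylic position C2 through the ene and 2,3-sigmatropic sequence. This gives the axial alcohol (1R,4R,5R)-5-chloro-4-[(E)-2-chloroethenyl]-4-methyl-2-methylidenecyclohexan-1-ol F6.
- PPh3 and hexachloroacetone at −20 °C replace the hydroxyl group by chloride with inversion and without allylic transposition. The route is rejoined at 22.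

**Further compounds**
F1 | step 3 | 1-tert-butyl 3-methyl 3-methyl-5-methylidene-2-oxocyclohexane-1,3-dicarboxylate (racemic) | CC1(C(=O)OC)CC(=C)CC(C(=O)OC(C)(C)C)C1=O
F2 | step 3 | 3-(methoxycarbonyl)-3-methyl-5-methylidene-2-oxocyclohexane-1-carboxylic acid (racemic, not isolated) | CC1(C(=O)OC)CC(=C)CC(C(=O)O)C1=O
F3 | step 3 | methyl 1-methyl-5-methylidene-2-oxocyclohexane-1-carboxylate (racemic) | CC1(C(=O)OC)CC(=C)CCC1=O
F4 | step 3 | methyl (1R)-1-methyl-5-methylidene-2-oxocyclohexane-1-carboxylate | C[C@@]1(C(=O)OC)CC(=C)CCC1=O
F0 | step 17 | none | none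
F5 | step 14 | (1R,2R)-2-chloro-1-[(E)-2-chloroethenyl]-1-methyl-5-methylidenecyclohexane | C[C@]1(/C=C/Cl)CC(=C)CC[C@H]1Cl
F6 | step 14 | (1R,4R,5R)-5-chloro-4-[(E)-2-chloroethenyl]-4-methyl-2-methylidenecyclohexan-1-ol | C[C@]1(/C=C/Cl)CC(=C)[C@H](O)C[C@H]1Cl
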